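The numbers in the tables are calculated on assumed constants.

The run so far is this very flask, followed for 8.00 d, and I want to know what it reads earlier and later than that.

- spring: substrate 1.6 M; catalyst 40 mM; added ligand 190 mM; the very flask that is asked about, followed so far
- flask: substrate 1.6 M; catalyst 40 mM; added ligand 190 mM; time 15 d

spring run (percent of the substrate charged)

| time / d | isomer of the product / % | target / % | substrate / % |
|---|---|---|---|
| 1.67 | 76.5 | 2.0 | 1.0 |
| 3.00 | 86.1 | 2.1 | 0.3 |
| 5.00 | 93.3 | 3.5 | 0.9 |
| 6.00 | 96.9 | 1.2 | 0 |
| 8.00 | 97.8 | 2.7 | 0.3 |

(standard deviation of a reading: 1 percentage point)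

- the analysis behind the earlier runs scatters by 1 percentage point, standard deviation

* share of isomer of the product in isomer of the product plus target at 12 min
* share of isomer of the product in isomer of the product plus target at 8.0 h
* share of isomer of the product in isomer of the product plus target at 15 d

1. The readings leave a gap: at 1.67 d the three species miss 20.5 % of the charge, and at 3.00 d they miss 11.5 %. Some unseen form therefore holds material, and I read its halving time as 1.59 d.

2. I place the asked times against that halving time in powers of ten. The earliest, 12 min, lies at −2.28 decades, so by this reckoning the isomer of the product is just starting there.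

3. The middle time, 8.0 h, lies at −0.679 decades, still short of one halving.

4. The latest time, 15 d, lies at 0.975 decades. If the halving goes on at the rate I read, my estimate for the gap at that time is 0.0624 % of the charge.

5. I carry the selectivity factor, the summed isomer readings over the summed target readings: 39.2, or 1.59 decades. The ratio reads 38.2 at the first reading and 36.2 at the last, with no trend beyond the scatter.

6. I therefore commit to one share on each rung, 97.5 %. The first reading stands at 1.67 d, so at 12 min and 8.0 h this share is my extension of the readings and no reading itself.

7. The forecast says 85 %, 93 % and 97.6 %. It differs from mine at the two earlier times, most at 12 min: “If target forms early, directly from substrate, while isomer arrives late through the intermediate, the early share could be much lower.”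

The flask gives 97.3 %, 97.3 % and 97.3 %, so the forecast is 12 percentage points low at 12 min.

    substrate + catalyst → catalyst + target (k = 9.80 × 10⁻⁵ M⁻¹ s⁻¹)
    catalyst + other conformer → catalyst + isomer of the product (k = 6.00 × 10⁻⁴ M⁻¹ s⁻¹)
    catalyst + added ligand ⇌ idle complex (K = 13.0 M⁻¹, k = 9.10 × 10⁻⁵ M⁻¹ s⁻¹)
    substrate ⇌ other conformer, settled at all times (K = 5.90)

With [other conformer] held at 5.9 times [substrate], and the same [catalyst] in both steps, isomer forms 36.1 times as fast as target. Carried to the neighbour with 0.64 M of substrate, my factor puts 2.49 % of the charge into target, and that flask holds 2.69 % at 15.0 d.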